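The closed, stirred vessel holds solid substrate under a held gas phase, and the readings, given in percent of the charge, hide what the runs share.

common to all: gas phase 3.3 mM (held)
- red: solid substrate 0.10 M; protic impurity 2.8 mM; run made earlier
- blue: solid substrate 0.10 M; protic impurity 4.4 mM; run made earlier
- teal: solid substrate 0.15 M; protic impurity 2 mM; run made earlier
- flask: solid substrate 0.10 M; protic impurity 2.00 mM; time 2.0 min

- red (time / s: target / %): 10.0: 0.4; 20.0: 0.7; 30.0: 1.5; 60.0: 5.4; 120: 12.9
- blue (time / s: target / %): 10.0: 0.2; 30.0: 2.2; 60.0: 5.3; 80.0: 8.1; 120: 13.0
- teal (time / s: target / %): 25.0: 0.2; 50.0: 2.0; 80.0: 5.5; 90.0: 6.3; 120: 8.2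

(each reading ± 0.5 percentage points)

- solid substrate is a solid; its amount is given per volume of the solution
- the earlier runs were read with a standard deviation of 0.5 percentage points
- at the start none of the gas phase is in solution
- at the start none of the solid substrate is in solution

- target at 2.0 min, in percent of the solid substrate charged
- the change that raises the amount of target at 2.0 min, in percent of the solid substrate charged most ("none" if none brings more than 2 percentage points) (dawn / winter / spring / summer / none)
- amount of target at 2.0 min, in percent of the solid substrate charged, after spring

- dawn: doubling the dissolution coefficient of the solid substrate, all else as stated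
- winter: doubling the solubility of the solid substrate, all else as stated
- spring: doubling the transfer coefficient of the gas phase, all else as stated
- summer: doubling the saturation concentration of gas phase, all else as stated

Turned into concentrations, target at 120 s stands at 12.9 mM in red, 13.0 mM in blue and 12.3 mM in teal. Blue holds 1.57 times red's impurity and yet matches it, while teal holds 1.50 times red's solid and yet shows less than red. Two amounts therefore make the answer: the charge, and the output, meaning the concentration of target made by that time, which in these runs looks zero-order in the solid charge, with a mean of 12.7 mM. Their ratio gives 12.7% for the flask, but red, blue and teal differ in charge and impurity, not in solubility, in a coefficient or in gas saturation, so this reckoning ranks none of the options. The forecast gives 12.5%, puts spring at 14.5% and names summer, holding that “Raising gas saturation should increase the rate”; its number lies 0.23 percentage points below this reckoning, which names no change.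

The flask gives 13.7%, an output of 13.7 mM, which is 1.000 mM above the mean of the runs, with 61.6% of the charge still solid at 2.00 min. The best change is winter, gaining 13 points against 4 points for summer, and spring gives 13.8%.

    gas phase ⇌ dissolved gas, rate k1*(csat - [dissolved gas]) (kL = 4.60 s⁻¹)
    starting material + dissolved gas → target (k = 2.90 L mol⁻¹ s⁻¹)
    dissolved gas + target → over-reacted product (k = 1.50 L mol⁻¹ s⁻¹)
    dissolved gas → decomposed reagent (k = 0.00780 s⁻¹)
    solid substrate ⇌ starting material, rate k5*(cs5 - [starting material]) while solid is left; crystals form when [starting material] > cs5 (solubility = 38.0 mM, k = 0.0140 s⁻¹)
    dissolved gas + protic impurity → quenched reagent (k = 4.90 L mol⁻¹ s⁻¹)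

At 0.17 M of solid substrate, the output from the runs gives 7.47%; that neighbour flask computes to 8.06%, an output of 13.7 mM.

(The runs are simulated for an exercise.)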